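The dihydrofuran ring is closed by joining its unsubstituted methylene carbon C3 to the benzene carbon C3a. Until then C3 is an inert methyl group: it belongs to an (S)-configured sec-alkyl aryl ether made from methyl (R)-lactate, which already holds the C2 stereocentre and the later 2-hydroxypropan-2-yl group. C3a is the only free position of the acylphloroglucinol ring, flanked by the oxygen-bearing carbons C4 and C7a, so it is brominated without ambiguity. A Pd(0)-catalysed C(sp3)–H arylation then links the methyl carbon to C3a through a six-membered palladacycle. The prenylated acylphloroglucinol core is built first by Friedel–Crafts acylation and C-prenylation, and MOM ethers cap all hydroxyl groups before the key step.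

Key step: step 8

Remark: bicyclic compounds are numbered as 2,3-dihydro-1-benzofuran (O1, C2, C3, C3a, C4 to C7, C7a). In the open-chain intermediates the phenyl ring is numbered from the acyl-bearing carbon (C1). The stereocentre of the target (C2) is S.

Step 1
Reactants: 1 phloroglucinol; 2 3-(4-methoxyphenyl)propanoic acid
Product: 3 3-(4-methoxyphenyl)-1-(2,4,6-trihydroxyphenyl)propan-1-one
Conditions: BF3·OEt2 (solvent), 85 °C; aq. NaOAc
Reagents that add atoms: none
Why: Friedel–Crafts acylation of the very electron-rich triol by the BF3-activated acid should stop after one acylation, because the new chelated ketone deactivates the ring and the three ring positions are equivalent.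

Step 2
Reactants: 3 trihydroxy ketone; 4 prenyl bromide
Product: 5 3-(4-methoxyphenyl)-1-[2,4,6-trihydroxy-3-(3-methylbut-2-en-1-yl)phenyl]propan-1-one
Conditions: DBU (1.1 equiv), THF, 0 °C to rt
Reagents that add atoms: none
Why: Base-mediated C-alkylation of the ambident acylphloroglucinol anion (a vinylogous triketone enolate) with the soft allylic bromide occurs at one of the two equivalent free ring carbons, and one equivalent of bromide holds back a second prenylation.

Step 3
Reactants: 5 C-prenyl trihydroxy ketone
Product: 6 1-[2,6-dihydroxy-4-(methoxymethoxy)-3-(3-methylbut-2-en-1-yl)phenyl]-3-(4-methoxyphenyl)propan-1-one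
Conditions: MOMCl (1.1 equiv), i-Pr2NEt, CH2Cl2, 0 °C
Reagents that add atoms: chloromethyl methyl ether, COCCl
Why: O-alkylation (acetal formation) should occur only at the 4-OH, which is para to the ketone, most acidic and not hydrogen-bonded, while the 2- and 6-OH groups are held in the chelate with the carbonyl group.

Step 4
Reactants: 6 4-O-MOM dihydroxy ketone; 7 methyl (R)-lactate
Product: 8 methyl (2S)-2-{3-hydroxy-5-(methoxymethoxy)-2-[3-(4-methoxyphenyl)propanoyl]-4-(3-methylbut-2-en-1-yl)phenoxy}propanoate
Conditions: PPh3, DIAD, THF, 0 °C to rt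
Reagents that add atoms: none
Why: Mitsunobu etherification with SN2 inversion at the lactate carbon sets the future C2 stereocentre as S; it should engage the 6-OH next to the free ring position rather than the 2-OH buttressed by the prenyl group, and the remaining chelated OH does not react further.

Step 5
Reactants: 8 (S)-aryloxypropanoate ester
Product: 10 tertiary alcohol 1-[2-hydroxy-6-{[(2S)-3-hydroxy-3-methylbutan-2-yl]oxy}-4-(methoxymethoxy)-3-(3-methylbut-2-en-1-yl)phenyl]-3-(4-methoxyphenyl)propan-1-one, via methyl ketone 9 (not isolated)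
Conditions: MeMgBr (3.5 equiv), THF, −40 to 0 °C; aq. NH4Cl
Reagents that add atoms: methylmagnesium bromide, C[Mg]Br
Why: Double Grignard addition to the activated α-aryloxy ester gives the tertiary alcohol, while the aryl ketone, flanked by two ortho substituents and tied up as the magnesium phenoxide chelate formed by the first equivalent, should not be attacked; the stereocentre is untouched because the intermediate methyl ketone is consumed faster than it enolises.

Step 6
Reactants: 10 tertiary alcohol
Product: 11 tris-MOM ether 1-[2,4-bis(methoxymethoxy)-6-{[(2S)-3-(methoxymethoxy)-3-methylbutan-2-yl]oxy}-3-(3-methylbut-2-en-1-yl)phenyl]-3-(4-methoxyphenyl)propan-1-one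
Conditions: NaH (2.1 equiv), MOMCl (3 equiv), THF–DMF, 0 °C to rt
Reagents that add atoms: chloromethyl methyl ether, COCCl
Why: Williamson-type acetalisation of the sodium phenoxide and the tertiary alkoxide caps the last two O–H groups, so that neither can attack a bromonium ion in step 7 or bind palladium in step 8.

Step 7
Reactants: 11 tris-MOM ether
Product: 12 aryl bromide 1-[3-bromo-4,6-bis(methoxymethoxy)-2-{[(2S)-3-(methoxymethoxy)-3-methylbutan-2-yl]oxy}-5-(3-methylbut-2-en-1-yl)phenyl]-3-(4-methoxyphenyl)propan-1-one
Conditions: NBS (1.05 equiv), MeCN, 0 °C, dark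
Reagents that add atoms: N-bromosuccinimide, O=C1CCC(=O)N1Br
Why: Electrophilic aromatic bromination goes to the only free position of the trialkoxy ring (the future C3a), which is ortho to two oxygens and para to the third and should therefore react far faster than the anisole ring or the prenyl double bond with NBS in the absence of acid or a nucleophile.

Step 8
Reactants: 12 aryl bromide
Product: 13 3-(4-methoxyphenyl)-1-[(2S)-4,6-bis(methoxymethoxy)-2-[2-(methoxymethoxy)propan-2-yl]-5-(3-methylbut-2-en-1-yl)-2,3-dihydro-1-benzofuran-7-yl]propan-1-one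
Conditions: Pd(OAc)2 (10 mol%), PCy3·HBF4 (20 mol%), PivOH (30 mol%), Cs2CO3 (1.5 equiv), mesitylene, 135 °C
Reagents that add atoms: none
Why: Oxidative addition of the C3a–Br bond to Pd(0)/PCy3, exchange of bromide for pivalate and concerted metalation–deprotonation of a C–H bond of the methyl group on C2 give a six-membered palladacycle (Pd, C3a, C7a, O1, C2, CH2), from which C(sp2)–C(sp3) reductive elimination forms the C3–C3a bond and returns Pd(0). The closest known reaction type is the Pd(0)/pivalate-catalysed intramolecular C(sp3)–H arylation of 2-bromoaryl alkyl ethers to 2,3-dihydrobenzofurans. The dihydrofuran ring is closed by ring contraction of that palladacycle in the reductive elimination, formally a 5-exo closure of the aryl carbon onto the methyl carbon. No stereocentre is formed; the S centre at C2, set in step 4, carries no acidic hydrogen and takes no part, so it should be retained. The step needs site selectivity among the C(sp3)–H bonds, and only the C2 methyl group can reach palladium in a six-membered ring, whereas the gem-dimethyl and MOM C–H bonds would need seven-membered or larger palladacycles and the C2–H bond a strained five-membered one. Chemoselectivity is secured by the MOM caps on every oxygen, which rule out Pd–alkoxide formation and C–O reductive elimination, and by the two ortho substituents that hold the ether side chain over the C–Pd bond.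

Step 9
Reactants: 13 tris-MOM dihydrobenzofuran
Product: 14 1-[(2S)-4,6-dihydroxy-2-(2-hydroxypropan-2-yl)-5-(3-methylbut-2-en-1-yl)-2,3-dihydro-1-benzofuran-7-yl]-3-(4-methoxyphenyl)propan-1-one (target)
Conditions: 3 M aq. HCl, MeOH, 40 °C
Reagents that add atoms: none
Why: Acid-catalysed transacetalisation with methanol removes the two aryl MOM ethers and the tertiary alkyl MOM ether as dimethoxymethane, under conditions that should be too mild to cyclise the prenyl group onto the neighbouring phenols or to ionise the tertiary alcohol.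

Compound list

1 | phloroglucinol (benzene-1,3,5-triol) | Oc1cc(O)cc(O)c1 | starting material
2 | 3-(4-methoxyphenyl)propanoic acid | COc1ccc(CCC(=O)O)cc1 | starting material
3 | 3-(4-methoxyphenyl)-1-(2,4,6-trihydroxyphenyl)propan-1-one | COc1ccc(CCC(=O)c2c(O)cc(O)cc2O)cc1 | intermediate
4 | prenyl bromide (1-bromo-3-methylbut-2-ene) | CC(C)=CCBr | starting material
5 | 3-(4-methoxyphenyl)-1-[2,4,6-trihydroxy-3-(3-methylbut-2-en-1-yl)phenyl]propan-1-one | COc1ccc(CCC(=O)c2c(O)cc(O)c(CC=C(C)C)c2O)cc1 | intermediate
6 | 1-[2,6-dihydroxy-4-(methoxymethoxy)-3-(3-methylbut-2-en-1-yl)phenyl]-3-(4-methoxyphenyl)propan-1-one | COc1ccc(CCC(=O)c2c(O)cc(OCOC)c(CC=C(C)C)c2O)cc1 | intermediate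
7 | methyl (R)-lactate (methyl (2R)-2-hydroxypropanoate) | C[C@@H](O)C(=O)OC | starting material
8 | methyl (2S)-2-{3-hydroxy-5-(methoxymethoxy)-2-[3-(4-methoxyphenyl)propanoyl]-4-(3-methylbut-2-en-1-yl)phenoxy}propanoate | COc1ccc(CCC(=O)c2c(O[C@@H](C)C(=O)OC)cc(OCOC)c(CC=C(C)C)c2O)cc1 | intermediate
9 | (3S)-3-{3-hydroxy-5-(methoxymethoxy)-2-[3-(4-methoxyphenyl)propanoyl]-4-(3-methylbut-2-en-1-yl)phenoxy}butan-2-one | COc1ccc(CCC(=O)c2c(O[C@@H](C)C(C)=O)cc(OCOC)c(CC=C(C)C)c2O)cc1 | intermediate (not isolated)
10 | 1-[2-hydroxy-6-{[(2S)-3-hydroxy-3-methylbutan-2-yl]oxy}-4-(methoxymethoxy)-3-(3-methylbut-2-en-1-yl)phenyl]-3-(4-methoxyphenyl)propan-1-one | COc1ccc(CCC(=O)c2c(O[C@@H](C)C(C)(C)O)cc(OCOC)c(CC=C(C)C)c2O)cc1 | intermediate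
11 | 1-[2,4-bis(methoxymethoxy)-6-{[(2S)-3-(methoxymethoxy)-3-methylbutan-2-yl]oxy}-3-(3-methylbut-2-en-1-yl)phenyl]-3-(4-methoxyphenyl)propan-1-one | COc1ccc(CCC(=O)c2c(O[C@@H](C)C(C)(C)OCOC)cc(OCOC)c(CC=C(C)C)c2OCOC)cc1 | intermediate
12 | 1-[3-bromo-4,6-bis(methoxymethoxy)-2-{[(2S)-3-(methoxymethoxy)-3-methylbutan-2-yl]oxy}-5-(3-methylbut-2-en-1-yl)phenyl]-3-(4-methoxyphenyl)propan-1-one | COc1ccc(CCC(=O)c2c(O[C@@H](C)C(C)(C)OCOC)c(Br)c(OCOC)c(CC=C(C)C)c2OCOC)cc1 | intermediate
13 | 3-(4-methoxyphenyl)-1-[(2S)-4,6-bis(methoxymethoxy)-2-[2-(methoxymethoxy)propan-2-yl]-5-(3-methylbut-2-en-1-yl)-2,3-dihydro-1-benzofuran-7-yl]propan-1-one | COc1ccc(CCC(=O)c2c(OCOC)c(CC=C(C)C)c(OCOC)c3c2O[C@H](C(C)(C)OCOC)C3)cc1 | intermediate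
14 | 1-[(2S)-4,6-dihydroxy-2-(2-hydroxypropan-2-yl)-5-(3-methylbut-2-en-1-yl)-2,3-dihydro-1-benzofuran-7-yl]-3-(4-methoxyphenyl)propan-1-one | COc1ccc(CCC(=O)c2c(O)c(CC=C(C)C)c(O)c3c2O[C@H](C(C)(C)O)C3)cc1 | target

Total step count: 9
Longest linear sequence: 9 steps (1 to 14)

Steps most likely to fail

Step 8. Oxidative addition at the doubly ortho-substituted, electron-rich C–Br bond may be slow, so that the aryl–palladium species is protonated (loss of bromine) or the catalyst decays before the methyl C–H bond is cleaved. The fallback closes the same C3–C3a bond by an aryllithium alkylation (Parham cyclisation) instead of C–H activation; it sets out from 6 and comes back at 13. Methyl (R)-oxirane-2-carboxylate is opened at C3 with HCl in ether to methyl (S)-3-chloro-2-hydroxypropanoate F1 (same spatial arrangement at C2, new descriptor). Mitsunobu coupling of F1 with 6 (PPh3, DIAD) should give, with inversion, the (R)-configured chloro ester F2. MeMgBr converts F2 into the chloro tertiary alcohol F3, and MOMCl/i-Pr2NEt/Bu4NI caps both hydroxyl groups to give the tris-MOM chloride F4. NBS in MeCN gives the aryl bromide F5. F5 is first converted into its lithium enolate (LiHMDS, 1.1 equiv, THF, −78 °C) to shield the ketone and then treated with t-BuLi (2.1 equiv); bromine–lithium exchange and 5-exo-tet displacement of chloride by the aryllithium should give 13.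

Step 5. The Grignard reagent may add to the aryl ketone, or the intermediate methyl ketone may enolise with loss of configuration. The fallback brings in the tertiary carbinol ready-made, so that no organometallic reagent meets the ketone; it sets out from 6 and comes back at 10. Shi epoxidation of 2-methylbut-2-ene (D-fructose-derived ketone, Oxone) should give (R)-2,2,3-trimethyloxirane F6. The caesium phenoxide of 6 (Cs2CO3, DMF, 70 °C, sealed tube) opens F6 at its secondary carbon with inversion and should give 10 directly, replacing steps 4 and 5.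

Step 2. O-alkylation and double C-alkylation may compete with the mono-C-prenylation. The fallback is an acid-mediated Friedel–Crafts prenylation of the neutral phenol 3 with 2-methylbut-3-en-2-ol and BF3·OEt2 in dioxane at room temperature, in which the prenyl cation is attacked by ring carbon and the reaction is stopped at partial conversion. It sets out from 3, comes back at 5 and makes no new compound (F0).

Further compounds

F1 | step 8 | methyl (2S)-3-chloro-2-hydroxypropanoate | COC(=O)[C@H](O)CCl
F2 | step 8 | methyl (2R)-3-chloro-2-{3-hydroxy-5-(methoxymethoxy)-2-[3-(4-methoxyphenyl)propanoyl]-4-(3-methylbut-2-en-1-yl)phenoxy}propanoate | COc1ccc(CCC(=O)c2c(O[C@@H](CCl)C(=O)OC)cc(OCOC)c(CC=C(C)C)c2O)cc1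
F3 | step 8 | 1-[2-{[(2R)-1-chloro-3-hydroxy-3-methylbutan-2-yl]oxy}-6-hydroxy-4-(methoxymethoxy)-5-(3-methylbut-2-en-1-yl)phenyl]-3-(4-methoxyphenyl)propan-1-one | COc1ccc(CCC(=O)c2c(O[C@@H](CCl)C(C)(C)O)cc(OCOC)c(CC=C(C)C)c2O)cc1
F4 | step 8 | 1-[2-{[(2R)-1-chloro-3-(methoxymethoxy)-3-methylbutan-2-yl]oxy}-4,6-bis(methoxymethoxy)-5-(3-methylbut-2-en-1-yl)phenyl]-3-(4-methoxyphenyl)propan-1-one | COc1ccc(CCC(=O)c2c(O[C@@H](CCl)C(C)(C)OCOC)cc(OCOC)c(CC=C(C)C)c2OCOC)cc1
F5 | step 8 | 1-[3-bromo-2-{[(2R)-1-chloro-3-(methoxymethoxy)-3-methylbutan-2-yl]oxy}-4,6-bis(methoxymethoxy)-5-(3-methylbut-2-en-1-yl)phenyl]-3-(4-methoxyphenyl)propan-1-one | COc1ccc(CCC(=O)c2c(O[C@@H](CCl)C(C)(C)OCOC)c(Br)c(OCOC)c(CC=C(C)C)c2OCOC)cc1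
F6 | step 5 | (3R)-2,2,3-trimethyloxirane | C[C@H]1OC1(C)C
F0 | step 2 | none | none
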